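## Retrosynthetic overview
1. Target ⇒ Sonogashira disconnection at C11–C12: alkynyl 1,2-dioxane + (E)-1-iodoundeca-1,10-diene. The polyene tail goes on last.
2. Alkynyl dioxane ⇒ C6–OMe exchange, then the key C3–O bond: H2O2 + MeOH + an acyclic keto enoate. An enantioselective 6-exo peroxa-Michael closure of the ketone perhydrate makes the ring and sets C3. C6 then follows by anomeric equilibration.
3. Keto enoate ⇒ Wittig at C2=C3 from 4-oxonon-8-ynal ⇒ acylation at C5–C6 of hex-5-ynoic acid chloride with the Grignard reagent of 2-(2-bromoethyl)-1,3-dioxolane.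
4. Vinyl iodide ⇒ Takai olefination of dec-9-enal ⇒ dec-9-en-1-ol.
5. Ring order: there is only one ring, the 1,2-dioxane, and it is formed in step 3.

Assumption: the absolute sense of induction in step 3 can only be fixed by experiment; the quinine-derived catalyst is written, and its commercial quinidine-derived pseudoenantiomer is used instead if the opposite C3 face is attacked.

## Route

Step 1
Reactants: 1 hex-5-ynoic acid; 2 2-(2-bromoethyl)-1,3-dioxolane
Product: 5 1-(1,3-dioxolan-2-yl)oct-7-yn-3-one, via hex-5-ynoyl chloride 3 (not isolated), via Grignard reagent 4 (not isolated)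
Conditions: 1, (COCl)2, DMF (cat.), CH2Cl2, 0 °C to rt, evaporate; 2, Mg, THF, ≤30 °C; add 4 (1.0 equiv) slowly to 3, THF, −78 °C
Reagents that add atoms: none
Why: Acid chloride formation followed by low-temperature Grignard acylation, in which at −78 °C in THF the acyl chloride reacts far faster than the product ketone or the alkyne C–H, so the addition stops at the ketone and no stereocenter is formed.

Step 2
Reactants: 5 1-(1,3-dioxolan-2-yl)oct-7-yn-3-one; 6 methyl (triphenylphosphoranylidene)acetate
Product: 8 methyl (2E)-6-oxoundec-2-en-10-ynoate, via keto aldehyde 7 (not isolated)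
Conditions: 2 M HCl, THF, rt; NaHCO3, extract (CH2Cl2); then 6, CH2Cl2, rt
Reagents that add atoms: none
Why: Acid-catalysed acetal hydrolysis followed by a Wittig olefination with a stabilised ylide, which takes only the aldehyde and not the ketone and gives the E-enoate (>20:1), while using 7 crude avoids its aldol and furan side reactions.

Step 3
Reactants: 8 methyl (2E)-6-oxoundec-2-en-10-ynoate
Product: 11 methyl 2-[(3S,6R)-6-methoxy-6-(pent-4-yn-1-yl)-1,2-dioxan-3-yl]acetate, via perhydrate 9 (not isolated), via dioxanol 10 (not isolated)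
Conditions: urea·H2O2 (3 equiv), quinine-derived squaramide 3-{[3,5-bis(trifluoromethyl)phenyl]amino}-4-{[(8α,9S)-6'-methoxycinchonan-9-yl]amino}cyclobut-3-ene-1,2-dione (10 mol%), CH2Cl2, 0 °C, 48 h; filter; then MeOH, CSA (30 mol%), rt, 12 h
Reagents that add atoms: hydrogen peroxide (delivered as urea·H2O2) OO; methanol CO
Why: Proposed new method: a catalytic enantioselective peroxa-Michael/hemiketalisation cascade in which H2O2 bridges a remote ketone and an unactivated enoate; H2O2 adds reversibly to the C6 ketone to give the stereolabile perhydrate 9, the quinuclidine nitrogen deprotonates its OOH group (pKa about 12) while the two squaramide N–H bonds hold the ester carbonyl and the developing enolate, and a chair-like 6-exo-trig closure delivers the terminal peroxy oxygen to the Si face of C3, forming the C3–O bond, the ring and the 3S centre, with the quinuclidinium proton quenching the enolate before it can attack O–O to give an epoxide; because 9 racemises through the ketone the closure is a dynamic kinetic process, and C6 is then set thermodynamically, since acid methanolysis of 10 through the cyclic peroxycarbenium ion gives the anomerically stabilised axial OMe with both carbon chains equatorial, which is 6R (OMe cis to CH2CO2Me); a squaramide is chosen because thioureas are desulfurised by H2O2; the closest known reaction types are the racemic secondary-amine-catalysed cyclisation of hydroperoxy (hemi)ketals onto enoates, the cinchona-amine-catalysed asymmetric hydroperoxidation of enones to cyclic peroxyhemiketals, and bifunctional cinchona-catalysed oxa-Michael cycloetherification, none of which has been shown enantioselectively for a hydroperoxide adding to an α,β-unsaturated ester.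

Step 4
Reactants: 12 dec-9-en-1-ol
Product: 13 dec-9-enal
Conditions: Cu(MeCN)4OTf (5 mol%), 2,2'-bipyridine (5 mol%), TEMPO (5 mol%), N-methylimidazole (10 mol%), air, MeCN, rt
Reagents that add atoms: none
Why: Copper/nitroxyl-catalysed aerobic alcohol oxidation stops cleanly at the aldehyde for primary aliphatic alcohols and leaves the terminal alkene untouched.

Step 5
Reactants: 13 dec-9-enal
Product: 14 (1E)-1-iodoundeca-1,10-diene
Conditions: CrCl2 (6 equiv), CHI3 (2 equiv), 1,4-dioxane–THF (6:1), 0 °C to rt
Reagents that add atoms: iodoform IC(I)I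
Why: Takai olefination, in which the gem-dichromium carbenoid adds to the aldehyde and eliminates through the less crowded arrangement to give the E-vinyl iodide (about 10:1 or better in dioxane-rich solvent, residual Z removed on AgNO3-silica) while the isolated alkene is inert to divalent chromium.

Step 6
Reactants: 11 methyl 2-[(3S,6R)-6-methoxy-6-(pent-4-yn-1-yl)-1,2-dioxan-3-yl]acetate; 14 (1E)-1-iodoundeca-1,10-diene
Product: 15 methyl 2-[(3S,6R)-6-[(6E)-hexadeca-6,15-dien-4-yn-1-yl]-6-methoxy-1,2-dioxan-3-yl]acetate
Conditions: PdCl2(PPh3)2 (5 mol%), CuI (10 mol%), Et3N (3 equiv), THF, rt, degassed, dark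
Reagents that add atoms: none
Why: Sonogashira coupling, in which oxidative addition of the vinyl iodide to zerovalent palladium and reductive elimination retain the E geometry, a tertiary amine at rt is too weak to deprotonate the ester α-carbon (so C3 is not lost by retro-Michael), and 3-alkoxy-1,2-dioxanes are dialkyl-type peroxides known to tolerate such room-temperature couplings, so C3 and C6 are untouched.

## Compound list
1 | hex-5-ynoic acid | C#CCCCC(=O)O | starting material
2 | 2-(2-bromoethyl)-1,3-dioxolane | BrCCC1OCCO1 | starting material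
3 | hex-5-ynoyl chloride | C#CCCCC(=O)Cl | intermediate
4 | [2-(1,3-dioxolan-2-yl)ethyl]magnesium bromide | Br[Mg]CCC1OCCO1 | intermediate
5 | 1-(1,3-dioxolan-2-yl)oct-7-yn-3-one | C#CCCCC(=O)CCC1OCCO1 | intermediate
6 | methyl (triphenylphosphoranylidene)acetate | COC(=O)C=P(c1ccccc1)(c1ccccc1)c1ccccc1 | starting material
7 | 4-oxonon-8-ynal | C#CCCCC(=O)CCC=O | intermediate
8 | methyl (2E)-6-oxoundec-2-en-10-ynoate | C#CCCCC(=O)CC/C=C/C(=O)OC | intermediate
9 | methyl (2E)-6-hydroperoxy-6-hydroxyundec-2-en-10-ynoate (C6 stereolabile) | C#CCCCC(O)(OO)CC/C=C/C(=O)OC | intermediate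
10 | methyl 2-[(3S)-6-hydroxy-6-(pent-4-yn-1-yl)-1,2-dioxan-3-yl]acetate (C6 anomers interconvert) | C#CCCCC1(O)CC[C@@H](CC(=O)OC)OO1 | intermediate
11 | methyl 2-[(3S,6R)-6-methoxy-6-(pent-4-yn-1-yl)-1,2-dioxan-3-yl]acetate | C#CCCC[C@]1(OC)CC[C@@H](CC(=O)OC)OO1 | intermediate
12 | dec-9-en-1-ol | C=CCCCCCCCCO | starting material
13 | dec-9-enal | C=CCCCCCCCC=O | intermediate
14 | (1E)-1-iodoundeca-1,10-diene | C=CCCCCCCC/C=C/I | intermediate
15 | methyl 2-[(3S,6R)-6-[(6E)-hexadeca-6,15-dien-4-yn-1-yl]-6-methoxy-1,2-dioxan-3-yl]acetate | C=CCCCCCCC/C=C/C#CCCC[C@]1(OC)CC[C@@H](CC(=O)OC)OO1 | target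

## Step count and risks
Total steps: 6. Longest linear sequence: 4 (steps 1, 2, 3, 6).

**Risk 1, step 3 (the new step).**
- Failure modes: the ester acceptor may be too unreactive, the enantioselectivity too low, the enolate may close to an epoxide, or H2O2 may N-oxidise the catalyst.
- The fallback uses known chemistry only. It replaces the conjugate addition by a stereospecific C–O alkylation whose stereocenter comes from a reagent-controlled allylation.
- It sets out from 7 and comes back at 11.

Crude 7 is allylated with (−)-Ipc2B(allyl) (from (+)-α-pinene; Et2O, −78 °C), which takes only the aldehyde, to give (9R)-9-hydroxydodec-11-en-1-yn-6-one F1. MsCl/Et3N gives (4R)-7-oxododec-1-en-11-yn-4-yl methanesulfonate F2. Urea·H2O2 and Sc(OTf)3 in MeOH convert the ketone into (4R)-7-hydroperoxy-7-methoxydodec-1-en-11-yn-4-yl methanesulfonate F3, as both ketal epimers. KOtBu/18-crown-6 closes the ring by 6-exo-tet SN2 displacement with inversion, and CSA/MeOH equilibrates the ketal carbon, giving (3R,6S)-3-methoxy-3-(pent-4-yn-1-yl)-6-(prop-2-en-1-yl)-1,2-dioxane F4. Ozonolysis of the alkene, which reacts far faster than the alkyne (CH2Cl2, −78 °C, Me2S), gives 2-[(3S,6R)-6-methoxy-6-(pent-4-yn-1-yl)-1,2-dioxan-3-yl]acetaldehyde F5. Pinnick oxidation (NaClO2, NaH2PO4, 2-methyl-2-butene) gives 2-[(3S,6R)-6-methoxy-6-(pent-4-yn-1-yl)-1,2-dioxan-3-yl]acetic acid F6, and TMSCHN2 gives 11.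

**Risk 2, step 6.**
- Failure modes: CuI, zerovalent palladium or free PPh3 may cleave the O–O bond, or the amine may fragment the dioxane.
- The fallback reverses the order of events, so that the peroxide never meets the metals.
- It sets out from 8 (with 14) and comes back at 15.

Sonogashira coupling of 8 with 14 under the step 6 conditions gives methyl (2E,12E)-6-oxodocosa-2,12,21-trien-10-ynoate F7. This is then put through the step 3 conditions, to which the enyne and the terminal alkene are inert. It passes through methyl (2E,12E)-6-hydroperoxy-6-hydroxydocosa-2,12,21-trien-10-ynoate F8 and methyl 2-[(3S)-6-[(6E)-hexadeca-6,15-dien-4-yn-1-yl]-6-hydroxy-1,2-dioxan-3-yl]acetate F9, and acid methanolysis gives 15.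

**Risk 3, step 5.**
- Failure mode: an unbranched aldehyde may give an E/Z mixture that is hard to separate and would be carried into the enyne.
- The fallback replaces the chromium olefination by syn-hydrometalation of an alkyne, which can only give the E isomer.
- It sets out from 13 and comes back at 14.

Dimethyl (1-diazo-2-oxopropyl)phosphonate with K2CO3 in MeOH (Ohira–Bestmann homologation) gives undec-1-en-10-yne F10. Cp2Zr(H)Cl (1.05 equiv, THF, 0 °C to rt) adds to the alkyne in preference to the alkene to give chlorobis(cyclopentadienyl)[(1E)-undeca-1,10-dien-1-yl]zirconium F11, and I2 cleaves the C–Zr bond with retention to give 14.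

## Further compounds
F1 | step 3 | (9R)-9-hydroxydodec-11-en-1-yn-6-one | C#CCCCC(=O)CC[C@@H](O)CC=C
F2 | step 3 | (4R)-7-oxododec-1-en-11-yn-4-yl methanesulfonate | C#CCCCC(=O)CC[C@@H](OS(C)(=O)=O)CC=C
F3 | step 3 | (4R)-7-hydroperoxy-7-methoxydodec-1-en-11-yn-4-yl methanesulfonate (both C7 epimers) | C#CCCCC(OC)(OO)CC[C@@H](OS(C)(=O)=O)CC=C
F4 | step 3 | (3R,6S)-3-methoxy-3-(pent-4-yn-1-yl)-6-(prop-2-en-1-yl)-1,2-dioxane | C#CCCC[C@]1(OC)CC[C@@H](CC=C)OO1
F5 | step 3 | 2-[(3S,6R)-6-methoxy-6-(pent-4-yn-1-yl)-1,2-dioxan-3-yl]acetaldehyde | C#CCCC[C@]1(OC)CC[C@@H](CC=O)OO1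
F6 | step 3 | 2-[(3S,6R)-6-methoxy-6-(pent-4-yn-1-yl)-1,2-dioxan-3-yl]acetic acid | C#CCCC[C@]1(OC)CC[C@@H](CC(=O)O)OO1
F7 | step 6 | methyl (2E,12E)-6-oxodocosa-2,12,21-trien-10-ynoate | C=CCCCCCCC/C=C/C#CCCCC(=O)CC/C=C/C(=O)OC
F8 | step 6 | methyl (2E,12E)-6-hydroperoxy-6-hydroxydocosa-2,12,21-trien-10-ynoate | C=CCCCCCCC/C=C/C#CCCCC(O)(OO)CC/C=C/C(=O)OC
F9 | step 6 | methyl 2-[(3S)-6-[(6E)-hexadeca-6,15-dien-4-yn-1-yl]-6-hydroxy-1,2-dioxan-3-yl]acetate | C=CCCCCCCC/C=C/C#CCCCC1(O)CC[C@@H](CC(=O)OC)OO1
F10 | step 5 | undec-1-en-10-yne | C=CCCCCCCCC#C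
F11 | step 5 | chlorobis(cyclopentadienyl)[(1E)-undeca-1,10-dien-1-yl]zirconium | C=CCCCCCCC/C=C/[Zr](Cl)(C1C=CC=C1)C1C=CC=C1
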